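**Plan**

1. Enabling feature: the one benzene ring carries OH on C2 and C4, a carbonyl carbon on C1 and the 10-phenyldecyl chain on C6. Oxygen sits on every second ring carbon, which is the imprint of a folded chain of 1,3-related carbonyl groups.
2. Retrosynthetic cuts: (i) the CH3–C(=O) bond of the acetyl group, back to a phenol-protected benzoic acid; (ii) the ring bond C1–C6, which unfolds the arene into a linear 3,5,7-triketo methyl ester; (iii) the C6–C7 chain bond of that ester, giving a C6 diketo ester and a C11 phenylalkanoyl donor.
3. Forward order: the diketo ester (from dehydroacetic acid) and the Weinreb amide (from 11-phenylundecanoic acid) are joined by trianion acylation. The only ring then closes by aldol condensation with aromatisation. O-methylation, saponification, methyllithium addition and demethylation complete the acetyl resorcinol.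
4. Stereochemistry: the target has no stereocentre and no stereogenic double bond, so nothing has to be set. The transient stereocentres of the aldol adduct disappear on aromatisation.
5. Numbering used below: the triketo ester is numbered from the ester carbon (C1) to the phenyl-bearing carbon (C17); the arene is numbered from the carbonyl-bearing carbon (C1).

Key step: step 4

Remark (assumption): LDA, methyllithium and magnesium methoxide are taken as commercial solutions and are not prepared in the flask.

**Route**

Step 1
Reactants: 1 dehydroacetic acid
Product: 3 methyl 3,5-dioxohexanoate, via methyl 2-acetyl-3,5-dioxohexanoate 2 (not isolated)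
Conditions: Mg(OMe)2 (2.5 equiv), MeOH, reflux; then cold aq. HCl
Reagents that add atoms: methanol, CO; magnesium methoxide, [Mg+2].[O-]C.[O-]C
Why: Lactone methanolysis followed by retro-Claisen deacetylation: methoxide opens the pyranone to the acetyl triketo ester 2, whose magnesium chelate should lose the C2 acetyl group as methyl acetate to leave the diketo ester.

Step 2
Reactants: 4 11-phenylundecanoic acid; 5 N,O-dimethylhydroxylamine hydrochloride
Product: 7 N-methoxy-N-methyl-11-phenylundecanamide, via acyl imidazolide 6 (not isolated)
Conditions: CDI (1.1 equiv), CH2Cl2, rt; then 5 (1.2 equiv), rt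
Reagents that add atoms: none
Why: CDI amide coupling (Weinreb amide formation): the acid is activated as its acyl imidazolide with loss of CO2, and the amine, freed from its salt by the imidazole released on activation, displaces imidazole.

Step 3
Reactants: 3 methyl 3,5-dioxohexanoate (twofold excess); 7 N-methoxy-N-methyl-11-phenylundecanamide
Product: 10 methyl 3,5,7-trioxo-17-phenylheptadecanoate, via trilithium trienolate 8 (not isolated), via trilithium tetrahedral adduct 9 (not isolated)
Conditions: LDA (3.3 equiv per 3), THF, −78 → 0 °C; then 7, 0 °C → rt; poured into cold 1 M HCl; crude product used promptly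
Reagents that add atoms: none
Why: Acylation of a polyketide-type trianion with a Weinreb amide: the terminal C6 carbanion, formed last and least delocalised, is the most nucleophilic site, and the chelated adduct 9 withholds the new ketone until the acidic quench, so that bond formation should stop at the C6–C7 bond.

Step 4
Reactants: 10 methyl 3,5,7-trioxo-17-phenylheptadecanoate
Product: 12 methyl 2,4-dihydroxy-6-(10-phenyldecyl)benzoate, via cyclic aldol adduct 11 (not isolated)
Conditions: K2CO3 (1.5 equiv), MeOH–THF, rt; then 1 M HCl, MeOH, rt
Reagents that add atoms: none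
Why: Carbonate removes a proton from C2, the most acidic carbon because it lies between the ester and the C3 ketone, and this enolate adds to the C7 ketone to join the future ring carbons C1 and C6; the β-hydroxy diketone 11 then loses water, under the acid finish if not before, and its two ring ketones enolise to the phenols. The closest known reaction type is the biomimetic aldol cyclisation of 3,5,7-triketo esters to 6-substituted 2,4-dihydroxybenzoates. The one ring closes in a 6-exo-trig aldol mode (6-enolendo for the C2=C3 enolate), which is geometrically favoured. No stereocentre is created in the product, since the two stereocentres of 11 are erased by dehydration and aromatisation. The step needs the aldol mode to beat Claisen closure of C6 onto the ester and lactonisation of the C5 enol oxygen onto the ester (4-hydroxy-2-pyranone); the ketone is the better electrophile, C2 is the most acidic carbon, a protic medium with a weakly coordinating potassium ion offers no chelate template for the Claisen mode, and methanol as solvent makes ester exchange degenerate.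

Step 5
Reactants: 12 methyl 2,4-dihydroxy-6-(10-phenyldecyl)benzoate
Product: 13 methyl 2,4-dimethoxy-6-(10-phenyldecyl)benzoate
Conditions: MeI (5 equiv), K2CO3 (4 equiv), DMF, 50 °C, closed vessel
Reagents that add atoms: iodomethane, CI
Why: Williamson ether synthesis on both phenoxides; the hydrogen-bonded 2-OH reacts more slowly, hence excess iodomethane and warming, and the methyl ester is unaffected.

Step 6
Reactants: 13 methyl 2,4-dimethoxy-6-(10-phenyldecyl)benzoate
Product: 14 2,4-dimethoxy-6-(10-phenyldecyl)benzoic acid
Conditions: KOH (10 equiv), DMSO–H2O 4:1, 90 °C; then cold 1 M HCl to pH 2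
Reagents that add atoms: potassium hydroxide, [K+].[OH-]; water, O
Why: Saponification (acyl-oxygen ester hydrolysis) of a di-ortho-substituted benzoate, which needs poorly solvated hydroxide in hot aqueous DMSO; the aryl methyl ethers and the saturated chain are inert, and cold acidification avoids decarboxylation of the electron-rich acid.

Step 7
Reactants: 14 2,4-dimethoxy-6-(10-phenyldecyl)benzoic acid
Product: 17 1-[2,4-dimethoxy-6-(10-phenyldecyl)phenyl]ethanone, via lithium carboxylate 15 (not isolated), via dilithium gem-diolate 16 (not isolated)
Conditions: MeLi (3.5 equiv), Et2O–THF, 0 °C → rt; inverse quench into cold 1 M HCl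
Reagents that add atoms: methyllithium, [Li]C
Why: Ketone synthesis from a carboxylic acid with an organolithium: the first equivalent forms the carboxylate 15, the second adds to give the gem-diolate 16, which cannot add again and collapses to the methyl ketone only on the inverse acidic quench, the two ortho substituents further shielding the ketone from over-addition.

Step 8
Reactants: 17 1-[2,4-dimethoxy-6-(10-phenyldecyl)phenyl]ethanone
Product: 19 1-[2,4-dihydroxy-6-(10-phenyldecyl)phenyl]ethanone, via bis(dibromoboryl) ether 18 (not isolated)
Conditions: BBr3 (5 equiv), CH2Cl2, −78 °C → rt; then H2O, 0 °C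
Reagents that add atoms: none
Why: Boron tribromide cleavage of aryl methyl ethers: boron coordinates each ether oxygen and bromide attacks the methyl group to give aryl borates that hydrolyse to the phenols, the ortho ether being activated by chelation to the ketone and the excess reagent reaching the para ether, while the ketone, the alkyl chain and the terminal phenyl ring should not react.

**Compound list**

1 | dehydroacetic acid (3-acetyl-4-hydroxy-6-methyl-2H-pyran-2-one) | CC(=O)C1=C(O)C=C(C)OC1=O | starting material
2 | methyl 2-acetyl-3,5-dioxohexanoate (not isolated) | COC(=O)C(C(C)=O)C(=O)CC(C)=O | intermediate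
3 | methyl 3,5-dioxohexanoate | COC(=O)CC(=O)CC(C)=O | intermediate
4 | 11-phenylundecanoic acid | OC(=O)CCCCCCCCCCc1ccccc1 | starting material
5 | N,O-dimethylhydroxylamine hydrochloride | CNOC.Cl | starting material
6 | 1-(1H-imidazol-1-yl)-11-phenylundecan-1-one (acyl imidazolide, not isolated) | O=C(CCCCCCCCCCc1ccccc1)n1ccnc1 | intermediate
7 | N-methoxy-N-methyl-11-phenylundecanamide | CON(C)C(=O)CCCCCCCCCCc1ccccc1 | intermediate
8 | trilithium trienolate of methyl 3,5-dioxohexanoate (not isolated) | [Li+].[Li+].[Li+].COC([O-])=CC([O-])=CC([O-])=C | intermediate
9 | trilithium salt of methyl 7-hydroxy-7-[methoxy(methyl)amino]-3,5-dioxo-17-phenylheptadecanoate (7-alkoxide, 2,4-dienolate; tetrahedral adduct, not isolated) | [Li+].[Li+].[Li+].COC(=O)C=C([O-])C=C([O-])CC([O-])(CCCCCCCCCCc1ccccc1)N(C)OC | intermediate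
10 | methyl 3,5,7-trioxo-17-phenylheptadecanoate | COC(=O)CC(=O)CC(=O)CC(=O)CCCCCCCCCCc1ccccc1 | intermediate
11 | methyl 2-hydroxy-4,6-dioxo-2-(10-phenyldecyl)cyclohexane-1-carboxylate (cyclic aldol adduct, stereoisomer mixture, not isolated) | COC(=O)C1C(=O)CC(=O)CC1(O)CCCCCCCCCCc1ccccc1 | intermediate
12 | methyl 2,4-dihydroxy-6-(10-phenyldecyl)benzoate | COC(=O)c1c(O)cc(O)cc1CCCCCCCCCCc1ccccc1 | intermediate
13 | methyl 2,4-dimethoxy-6-(10-phenyldecyl)benzoate | COC(=O)c1c(OC)cc(OC)cc1CCCCCCCCCCc1ccccc1 | intermediate
14 | 2,4-dimethoxy-6-(10-phenyldecyl)benzoic acid | OC(=O)c1c(OC)cc(OC)cc1CCCCCCCCCCc1ccccc1 | intermediate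
15 | lithium 2,4-dimethoxy-6-(10-phenyldecyl)benzoate (not isolated) | [Li+].[O-]C(=O)c1c(OC)cc(OC)cc1CCCCCCCCCCc1ccccc1 | intermediate
16 | dilithium 1-[2,4-dimethoxy-6-(10-phenyldecyl)phenyl]ethane-1,1-diolate (not isolated) | [Li+].[Li+].CC([O-])([O-])c1c(OC)cc(OC)cc1CCCCCCCCCCc1ccccc1 | intermediate
17 | 1-[2,4-dimethoxy-6-(10-phenyldecyl)phenyl]ethanone | CC(=O)c1c(OC)cc(OC)cc1CCCCCCCCCCc1ccccc1 | intermediate
18 | 1-[2,4-bis(dibromoboranyloxy)-6-(10-phenyldecyl)phenyl]ethanone (idealised borate, not isolated) | CC(=O)c1c(OB(Br)Br)cc(OB(Br)Br)cc1CCCCCCCCCCc1ccccc1 | intermediate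
19 | 1-[2,4-dihydroxy-6-(10-phenyldecyl)phenyl]ethanone (achiral) | CC(=O)c1c(O)cc(O)cc1CCCCCCCCCCc1ccccc1 | target

**Summary**

Total step count: 8.
Longest linear sequence: 7 steps (1 → 3 → 4 → 5 → 6 → 7 → 8; the branch through step 2 is equally long).

**Steps most likely to fail**

Step 3 (trianion acylation). The third deprotonation may be incomplete, or protons may pass from the amide or the adduct to the terminal carbanion. The triketo ester may also cyclise in an uncontrolled way during work-up.

The fallback sets out from 7 and comes back to the route at 10; it masks the carboxyl end as a dioxinone and frees it only at the end. Commercial 2,2,6-trimethyl-4H-1,3-dioxin-4-one is deprotonated at the methyl group (LiHMDS, THF, −78 °C) and acetylated with acetyl chloride to give 2,2-dimethyl-6-(2-oxopropyl)-4H-1,3-dioxin-4-one F1. Double deprotonation of this ketone (LDA, THF, −78 °C) and acylation at its terminal methyl carbon with 7 should give 2,2-dimethyl-6-(2,4-dioxo-14-phenyltetradecyl)-4H-1,3-dioxin-4-one F2. Heating this in toluene at 110 °C with methanol should expel acetone by retro-[4+2] cleavage, and the acyl ketene 17-phenylheptadec-1-ene-1,3,5,7-tetrone F3 is trapped by methanol as the triketo ester 10.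

Step 4 (aldol aromatisation). The chain may close in the wrong mode: O-acylation to a 4-hydroxy-2-pyranone or Claisen closure to an acylphloroglucinol. The reaction may also stall at the undehydrated aldol stage.

The fallback gives up ring construction and attaches the chain to a preformed resorcinol ring; it sets out from 4 and comes back at 17. The acid is esterified with N-hydroxyphthalimide (DIC, cat. DMAP, CH2Cl2) to the redox-active ester 1,3-dioxoisoindolin-2-yl 11-phenylundecanoate F4. A nickel-catalysed decarboxylative Negishi coupling with (3,5-dimethoxyphenyl)zinc chloride (NiCl2·glyme, 4,4'-di-tert-butyl-2,2'-bipyridine, THF–DMF, rt) should then give 1,3-dimethoxy-5-(10-phenyldecyl)benzene F5. Friedel–Crafts acetylation (AcCl, SnCl4, CH2Cl2, −20 → 0 °C) is expected at the ring carbon flanked by the chain and one methoxy group and para to the other, as is usual for 5-alkylresorcinol dimethyl ethers. The far less electron-rich terminal phenyl ring should stay untouched, and the product is 17, which continues with step 8.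

Step 7 (methyllithium on the hindered acid). Addition to the crowded carboxylate may be incomplete, or a second addition may occur during the quench. The hindered hydrolysis of step 6 that feeds this step may also be slow.

The fallback avoids both the acid and the organolithium step by changing the oxidation level; it sets out from 13 and comes back at 17. Reduction with LiAlH4 (THF, reflux) should give [2,4-dimethoxy-6-(10-phenyldecyl)phenyl]methanol F6, kept away from acid because of its electron-rich benzylic position. Oxidation with MnO2 (CH2Cl2, rt) gives 2,4-dimethoxy-6-(10-phenyldecyl)benzaldehyde F7. Addition of MeMgBr (THF, 0 °C) gives racemic 1-[2,4-dimethoxy-6-(10-phenyldecyl)phenyl]ethanol F8, and Dess–Martin oxidation (CH2Cl2, NaHCO3, rt) removes the stereocentre again and delivers 17.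

**Further compounds**

F1 | step 3 | 2,2-dimethyl-6-(2-oxopropyl)-4H-1,3-dioxin-4-one | CC(=O)CC1=CC(=O)OC(C)(C)O1
F2 | step 3 | 2,2-dimethyl-6-(2,4-dioxo-14-phenyltetradecyl)-4H-1,3-dioxin-4-one | CC1(C)OC(=O)C=C(CC(=O)CC(=O)CCCCCCCCCCc2ccccc2)O1
F3 | step 3 | 17-phenylheptadec-1-ene-1,3,5,7-tetrone (acyl ketene, not isolated) | O=C=CC(=O)CC(=O)CC(=O)CCCCCCCCCCc1ccccc1
F4 | step 4 | 1,3-dioxoisoindolin-2-yl 11-phenylundecanoate | O=C(CCCCCCCCCCc1ccccc1)ON1C(=O)c2ccccc2C1=O
F5 | step 4 | 1,3-dimethoxy-5-(10-phenyldecyl)benzene | COc1cc(OC)cc(CCCCCCCCCCc2ccccc2)c1
F6 | step 7 | [2,4-dimethoxy-6-(10-phenyldecyl)phenyl]methanol | OCc1c(OC)cc(OC)cc1CCCCCCCCCCc1ccccc1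
F7 | step 7 | 2,4-dimethoxy-6-(10-phenyldecyl)benzaldehyde | O=Cc1c(OC)cc(OC)cc1CCCCCCCCCCc1ccccc1
F8 | step 7 | 1-[2,4-dimethoxy-6-(10-phenyldecyl)phenyl]ethanol (racemic) | CC(O)c1c(OC)cc(OC)cc1CCCCCCCCCCc1ccccc1
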